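**Plan**

- Retrosynthesis: ring C is cut at O1–C2 (phenol adding to an ynone) and at C3–C4 (acetylide plus aldehyde). This leaves a penta-oxygenated benzaldehyde and a ring B alkyne made from isovanillin.
- The aldehyde carbon (C4) and the 5-oxygen are the two ends of a cleaved furan C2=C3 bond, so the aldehyde comes from a benzofuran.
- Ring A of that benzofuran is cut at C5–C6 (flavone numbering) back to a 4-(3-furyl)cyclobutenone, made from dimethyl squarate and 3-furyllithium.
- Enabling feature: the C7 and C8 methoxyls sit between oxygen-bearing C6 and C8a, which is the four-carbon dimethoxy-dione pattern of dimethyl squarate. C4a, C5 and the 5-oxygen are C3, C2 and O of a furan.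
- Forward order: cyclobutenone, then ring A by thermal ring expansion, then furan cleavage, ynone formation with the intact ring B piece, and ring C closed last.
- Stereochemistry: the target has none; the carbinol centres made on the way are racemic and are erased in steps 3 and 10.

Key step: step 3

Remark: compounds 4, 5, 7, 10 and 18 are racemic; the SMILES of 10 shows one enantiomer of the cis pair.

**Route**

Step 1
Reactants: 1 3-bromofuran; 2 dimethyl squarate
Product: 4 (±)-4-(furan-3-yl)-4-hydroxy-2,3-dimethoxycyclobut-2-en-1-one, via furan-3-yllithium 3 (not isolated)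
Conditions: 1, n-BuLi, THF, −78 °C; cannulate into 2, THF, −78 °C; sat. aq NH4Cl at −78 °C
Reagents that add atoms: none
Why: Bromine–lithium exchange at −78 °C should give the 3-furyl anion without drift to the 2-lithio isomer, and its 1,2-addition to one of the two equivalent squarate carbonyls is the standard entry to 4-hydroxycyclobutenones; the new carbinol centre is racemic and is lost in step 3.

Step 2
Reactants: 4 (±)-4-(furan-3-yl)-4-hydroxy-2,3-dimethoxycyclobut-2-en-1-one
Product: 5 (±)-4-(furan-3-yl)-2,3-dimethoxy-4-(methoxymethoxy)cyclobut-2-en-1-one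
Conditions: MOMCl, iPr2NEt, n-Bu4NI (cat.), CH2Cl2, 0 °C to rt
Reagents that add atoms: chloromethyl methyl ether (MOMCl), COCCl
Why: Williamson-type acetal formation with the very electrophilic MOMCl and a non-nucleophilic amine base should cap the tertiary carbinol without opening the base-sensitive four-membered ring.

Step 3
Reactants: 5 (±)-4-(furan-3-yl)-2,3-dimethoxy-4-(methoxymethoxy)cyclobut-2-en-1-one
Product: 8 5,6-dimethoxy-4-(methoxymethoxy)-1-benzofuran-7-ol, via vinylketene 6 (not isolated), via bicyclic dienone 7 (not isolated)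
Conditions: degassed toluene (0.02 M), reflux (110 °C), Ar
Reagents that add atoms: none
Why: Heating opens the cyclobutenone by a conrotatory four-electron electrocyclic ring opening in which the donor methoxymethoxy group turns outward, so vinylketene 6 carries the furan cis to the ketene; the ketene carbon then bonds to furan C2 in a thermally allowed disrotatory six-electron electrocyclisation to dienone 7, and a proton shift from C7a to the carbonyl oxygen gives phenol 8. The closest known reaction type is the Moore rearrangement of 4-aryl- and 4-heteroaryl-4-oxycyclobutenones to hydroquinones and their monoethers. The one ring formed, ring A, closes by 6π electrocyclisation with formation of the C7–C7a bond of the benzofuran, which is the C5–C6 bond of the flavone. No stereocentre is created, and the carbinol centre of 5 and the C7a centre of 7 both vanish on aromatisation. Two selectivities are needed: outward rotation of the oxygen substituent, which is the normal torquoselectivity of a donor at C4 of a cyclobutenone, and closure at furan C2 in preference to C4, which is secured because C2 is the alpha carbon with the larger HOMO coefficient and only this closure can end in a benzenoid benzofuran, while C4 closure would lead to an ortho-quinoid 2-benzofuran. The two hydroquinone oxygens emerge distinct, the former carbinol oxygen as the MOM ether at C4 and the former ketene oxygen as the free phenol at C7.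

Step 4
Reactants: 8 5,6-dimethoxy-4-(methoxymethoxy)-1-benzofuran-7-ol
Product: 9 5,6-dimethoxy-4,7-bis(methoxymethoxy)-1-benzofuran
Conditions: MOMCl, iPr2NEt, CH2Cl2, 0 °C to rt, Ar
Reagents that add atoms: chloromethyl methyl ether (MOMCl), COCCl
Why: Phenol O-alkylation (Williamson type) removes the oxidation-prone free hydroquinone monoether before the oxidative step, and the group chosen leaves in the same acid step that later frees the ring C oxygen.

Step 5
Reactants: 9 5,6-dimethoxy-4,7-bis(methoxymethoxy)-1-benzofuran
Product: 12 2-hydroxy-4,5-dimethoxy-3,6-bis(methoxymethoxy)benzaldehyde, via cis-diol 10 (not isolated), via aryl formate 11 (not isolated)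
Conditions: OsO4 (2 mol %), NaIO4 (4 equiv), 2,6-lutidine, 1,4-dioxane/H2O (3:1), rt; extractive work-up; then K2CO3 (cat.), MeOH, 0 °C
Reagents that add atoms: osmium tetroxide, O=[Os](=O)(=O)=O; sodium periodate, [Na+].[O-]I(=O)(=O)=O
Why: Lemieux–Johnson cleavage, in which OsO4 should dihydroxylate the enol-ether-like C2=C3 bond of the benzofuran in preference to the fully substituted benzene ring, NaIO4 cleaves hemiacetal diol 10 to aldehyde formate 11, and mild methanolysis of the aryl formate frees the phenol, so the furan acts as a masked ortho-hydroxy aldehyde.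

Step 6
Reactants: 12 2-hydroxy-4,5-dimethoxy-3,6-bis(methoxymethoxy)benzaldehyde
Product: 13 2-(benzyloxy)-4,5-dimethoxy-3,6-bis(methoxymethoxy)benzaldehyde
Conditions: BnBr, K2CO3, DMF, 50 °C
Reagents that add atoms: benzyl bromide, BrCc1ccccc1
Why: Williamson benzylation of the salicylaldehyde hydroxyl blocks the future 5-oxygen with an acid-stable group, so that only the other ortho oxygen can later close the pyranone.

Step 7
Reactants: 14 isovanillin
Product: 15 3-(benzyloxy)-4-methoxybenzaldehyde
Conditions: BnBr, K2CO3, DMF, rt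
Reagents that add atoms: benzyl bromide, BrCc1ccccc1
Why: Routine Williamson benzylation of a phenol protects the 3'-oxygen with the same group used at O5, so both fall in the last step.

Step 8
Reactants: 15 3-(benzyloxy)-4-methoxybenzaldehyde
Product: 16 2-(benzyloxy)-4-ethynyl-1-methoxybenzene
Conditions: dimethyl (1-diazo-2-oxopropyl)phosphonate, K2CO3, MeOH, 0 °C to rt
Reagents that add atoms: dimethyl (1-diazo-2-oxopropyl)phosphonate, CC(=O)C(=[N+]=[N-])P(=O)(OC)OC
Why: Seyferth–Gilbert homologation with the Ohira–Bestmann reagent converts aryl aldehydes, electron-rich ones included, into terminal alkynes in one operation under mild carbonate conditions.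

Step 9
Reactants: 16 2-(benzyloxy)-4-ethynyl-1-methoxybenzene; 13 2-(benzyloxy)-4,5-dimethoxy-3,6-bis(methoxymethoxy)benzaldehyde
Product: 18 (±)-1-[2-(benzyloxy)-4,5-dimethoxy-3,6-bis(methoxymethoxy)phenyl]-3-[3-(benzyloxy)-4-methoxyphenyl]prop-2-yn-1-ol, via lithium acetylide 17 (not isolated)
Conditions: 16, n-BuLi, THF, −78 °C; then 13, −78 to 0 °C; sat. aq NH4Cl
Reagents that add atoms: none
Why: 1,2-Addition of a small, linear lithium acetylide to an aldehyde tolerates the two ortho substituents and forms the C3–C4 bond; the carbinol centre is racemic and is removed by the next oxidation.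

Step 10
Reactants: 18 (±)-1-[2-(benzyloxy)-4,5-dimethoxy-3,6-bis(methoxymethoxy)phenyl]-3-[3-(benzyloxy)-4-methoxyphenyl]prop-2-yn-1-ol
Product: 19 1-[2-(benzyloxy)-4,5-dimethoxy-3,6-bis(methoxymethoxy)phenyl]-3-[3-(benzyloxy)-4-methoxyphenyl]prop-2-yn-1-one
Conditions: activated MnO2 (excess), CH2Cl2, rt
Reagents that add atoms: none
Why: MnO2 oxidation is selective for benzylic and propargylic alcohols and is neutral, so the MOM and benzyl ethers and the alkyne are untouched.

Step 11
Reactants: 19 1-[2-(benzyloxy)-4,5-dimethoxy-3,6-bis(methoxymethoxy)phenyl]-3-[3-(benzyloxy)-4-methoxyphenyl]prop-2-yn-1-one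
Product: 21 5-(benzyloxy)-2-[3-(benzyloxy)-4-methoxyphenyl]-6-hydroxy-7,8-dimethoxy-4H-chromen-4-one, via dihydroxy ynone 20 (not isolated)
Conditions: HCl (ca. 1 M in MeOH), THF co-solvent, 50 °C
Reagents that add atoms: none
Why: Acid-catalysed acetal exchange removes both MOM ethers, and the phenol ortho to the ynone then adds 6-endo-dig (oxa-Michael) to the protonated ynone to close ring C, the other ortho oxygen being benzylated and the second free phenol being too far away to cyclise.

Step 12
Reactants: 21 5-(benzyloxy)-2-[3-(benzyloxy)-4-methoxyphenyl]-6-hydroxy-7,8-dimethoxy-4H-chromen-4-one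
Product: 22 5,6,3'-trihydroxy-7,8,4'-trimethoxyflavone
Conditions: H2 (1 atm), 10% Pd/C, EtOAc/MeOH (1:1), rt
Reagents that add atoms: none
Why: Catalytic hydrogenolysis of aryl benzyl ethers on Pd/C is standard for benzylated flavones, whose C2=C3 bond is a vinylogous ester inside the pyranone and should survive if the reaction is stopped after uptake of two equivalents of hydrogen.

**Compound list**

1 | 3-bromofuran | Brc1ccoc1 | starting material
2 | dimethyl squarate (3,4-dimethoxycyclobut-3-ene-1,2-dione) | COC1=C(OC)C(=O)C1=O | starting material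
3 | furan-3-yllithium | [Li]c1ccoc1 | intermediate
4 | (±)-4-(furan-3-yl)-4-hydroxy-2,3-dimethoxycyclobut-2-en-1-one | COC1=C(OC)C(O)(c2ccoc2)C1=O | intermediate
5 | (±)-4-(furan-3-yl)-2,3-dimethoxy-4-(methoxymethoxy)cyclobut-2-en-1-one | COCOC1(c2ccoc2)C(OC)=C(OC)C1=O | intermediate
6 | (3Z)-4-(furan-3-yl)-2,3-dimethoxy-4-(methoxymethoxy)buta-1,3-dien-1-one (vinylketene, furyl cis to the ketene carbon) | O=C=C(OC)/C(OC)=C(/OCOC)c1ccoc1 | intermediate
7 | (±)-5,6-dimethoxy-4-(methoxymethoxy)-1-benzofuran-7(7aH)-one | COCOC1=C2C=COC2C(=O)C(OC)=C1OC | intermediate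
8 | 5,6-dimethoxy-4-(methoxymethoxy)-1-benzofuran-7-ol | COCOc1c(OC)c(OC)c(O)c2occc12 | intermediate
9 | 5,6-dimethoxy-4,7-bis(methoxymethoxy)-1-benzofuran | COCOc1c(OC)c(OC)c(OCOC)c2occc12 | intermediate
10 | (2R*,3S*)-5,6-dimethoxy-4,7-bis(methoxymethoxy)-2,3-dihydro-1-benzofuran-2,3-diol (cis, racemic) | COCOc1c(OC)c(OC)c(OCOC)c2O[C@@H](O)[C@@H](O)c12 | intermediate
11 | 2-formyl-4,5-dimethoxy-3,6-bis(methoxymethoxy)phenyl formate | COCOc1c(OC)c(OC)c(OCOC)c(OC=O)c1C=O | intermediate
12 | 2-hydroxy-4,5-dimethoxy-3,6-bis(methoxymethoxy)benzaldehyde | COCOc1c(OC)c(OC)c(OCOC)c(O)c1C=O | intermediate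
13 | 2-(benzyloxy)-4,5-dimethoxy-3,6-bis(methoxymethoxy)benzaldehyde | COCOc1c(OC)c(OC)c(OCOC)c(OCc2ccccc2)c1C=O | intermediate
14 | isovanillin (3-hydroxy-4-methoxybenzaldehyde) | COc1ccc(C=O)cc1O | starting material
15 | 3-(benzyloxy)-4-methoxybenzaldehyde | COc1ccc(C=O)cc1OCc1ccccc1 | intermediate
16 | 2-(benzyloxy)-4-ethynyl-1-methoxybenzene | COc1ccc(C#C)cc1OCc1ccccc1 | intermediate
17 | lithium [3-(benzyloxy)-4-methoxyphenyl]acetylide | [Li]C#Cc1ccc(OC)c(OCc2ccccc2)c1 | intermediate
18 | (±)-1-[2-(benzyloxy)-4,5-dimethoxy-3,6-bis(methoxymethoxy)phenyl]-3-[3-(benzyloxy)-4-methoxyphenyl]prop-2-yn-1-ol | COCOc1c(OC)c(OC)c(OCOC)c(OCc2ccccc2)c1C(O)C#Cc1ccc(OC)c(OCc2ccccc2)c1 | intermediate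
19 | 1-[2-(benzyloxy)-4,5-dimethoxy-3,6-bis(methoxymethoxy)phenyl]-3-[3-(benzyloxy)-4-methoxyphenyl]prop-2-yn-1-one | COCOc1c(OC)c(OC)c(OCOC)c(OCc2ccccc2)c1C(=O)C#Cc1ccc(OC)c(OCc2ccccc2)c1 | intermediate
20 | 1-[2-(benzyloxy)-3,6-dihydroxy-4,5-dimethoxyphenyl]-3-[3-(benzyloxy)-4-methoxyphenyl]prop-2-yn-1-one | Oc1c(OC)c(OC)c(O)c(OCc2ccccc2)c1C(=O)C#Cc1ccc(OC)c(OCc2ccccc2)c1 | intermediate
21 | 5-(benzyloxy)-2-[3-(benzyloxy)-4-methoxyphenyl]-6-hydroxy-7,8-dimethoxy-4H-chromen-4-one | COc1ccc(-c2cc(=O)c3c(OCc4ccccc4)c(O)c(OC)c(OC)c3o2)cc1OCc1ccccc1 | intermediate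
22 | 5,6,3'-trihydroxy-7,8,4'-trimethoxyflavone (5,6-dihydroxy-2-(3-hydroxy-4-methoxyphenyl)-7,8-dimethoxy-4H-chromen-4-one) | COc1ccc(-c2cc(=O)c3c(O)c(O)c(OC)c(OC)c3o2)cc1O | target

**Step count and risks**

Total steps: 12. Longest linear sequence: 10 (steps 1–6, then 9–12). The ring B branch is steps 7–8.

Steps most likely to fail:

1. Step 3 (ring expansion). The vinylketene may decompose or lose its acetal before it closes, and the very electron-rich phenol may oxidise in air during isolation. The fallback sets out from 4 and returns at 9.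
   - Unprotected carbinol 4 is heated in degassed p-xylene at reflux, the free-hydroxyl variant of the same rearrangement, to give 5,6-dimethoxy-1-benzofuran-4,7-diol F1.
   - F1 is oxidised on work-up with Ag2O to the stable, easily purified 5,6-dimethoxy-1-benzofuran-4,7-dione F2.
   - Reduction with aqueous Na2S2O4 returns F1, which is alkylated on both oxygens with NaH and MOMCl in DMF to give 9.
   - Nothing is lost by the missing differentiation, because the benzofuran skeleton already tells the two oxygens apart: C4–O lies ortho to the future aldehyde and C7–O ortho to the furan oxygen.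

2. Step 5 (furan cleavage). Osmylation of the aromatic furan bond may be slow, and the oxidant may attack the penta-oxygenated benzene ring instead. The fallback sets out from 9 and returns at 12.
   - Ozone is used in place of the metal-oxo/glycol route: O3, CH2Cl2/MeOH, −78 °C, dosed to a Sudan Red 7B end point, then Me2S.
   - Direct cycloaddition to C2=C3 and cycloreversion should give the same aryl formate 11, which is methanolysed as before to 12.
   - No compound outside the list arises (F0).

3. Step 11 (deprotection and ring C closure). The freed phenol may close 5-exo-dig to the aurone, or the sequence may stall at the open hydroxy ynone or its methanol adduct. The fallback sets out from 19 and returns at 21.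
   - The alkyne is first converted with Et2NH in EtOH at rt (conjugate addition) into (2E)-1-[2-(benzyloxy)-4,5-dimethoxy-3,6-bis(methoxymethoxy)phenyl]-3-[3-(benzyloxy)-4-methoxyphenyl]-3-(diethylamino)prop-2-en-1-one F3.
   - HCl in MeOH then removes the MOM ethers to give (2E)-1-[2-(benzyloxy)-3,6-dihydroxy-4,5-dimethoxyphenyl]-3-[3-(benzyloxy)-4-methoxyphenyl]-3-(diethylamino)prop-2-en-1-one F4.
   - In F4 the ortho phenol displaces diethylamine by addition–elimination at the β-carbon, a path that can only give the six-membered pyranone 21.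

Further compounds
F1 | step 3 | 5,6-dimethoxy-1-benzofuran-4,7-diol | COc1c(OC)c(O)c2occc2c1O
F2 | step 3 | 5,6-dimethoxy-1-benzofuran-4,7-dione | COC1=C(OC)C(=O)c2occc2C1=O
F0 | step 5 | none | none
F3 | step 11 | (2E)-1-[2-(benzyloxy)-4,5-dimethoxy-3,6-bis(methoxymethoxy)phenyl]-3-[3-(benzyloxy)-4-methoxyphenyl]-3-(diethylamino)prop-2-en-1-one | COCOc1c(OC)c(OC)c(OCOC)c(OCc2ccccc2)c1C(=O)/C=C(/N(CC)CC)c1ccc(OC)c(OCc2ccccc2)c1
F4 | step 11 | (2E)-1-[2-(benzyloxy)-3,6-dihydroxy-4,5-dimethoxyphenyl]-3-[3-(benzyloxy)-4-methoxyphenyl]-3-(diethylamino)prop-2-en-1-one | Oc1c(OC)c(OC)c(O)c(OCc2ccccc2)c1C(=O)/C=C(/N(CC)CC)c1ccc(OC)c(OCc2ccccc2)c1
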